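# Digriseophene A by two-fold double Michael spiroannulation and reductive unlocking

## The problem

Digriseophene A (19) is an achiral, two-fold symmetric dimer in which two griseophenone-type benzophenones are joined by one methylene carbon at ring A C3 of each half, between the C2 hydroxyl and the C4 methoxyl (ring A numbered from the ketone: C1 acyl, C2 OH, C3 CH2, C4 OMe, C5 H, C6 OH). Each carbonyl carries four ortho substituents, two hydroxyls on ring A and a methoxyl and a methyl on ring B, so direct acylation of one finished ring by the other is unattractive. The oxygens must be told apart twice: ring A has one methyl ether among three oxygens, and ring B has a methyl ether at C2' beside a free phenol at C4'. The target has no stereocentre, so any stereocentre that appears on the way is transient, controls nothing and only has to be erasable. Three features will not survive rough treatment: the six free phenols on electron-rich rings are easily oxidised to spiro-grisans or quinone methides, the bis(ortho-hydroxyaryl)methane link can be cleaved or scrambled by hot aqueous base or strong acid once its flanking phenols are free, and the 2-hydroxy-2'-methoxybenzophenone unit can close to a xanthone under forcing base. The enabling feature is the relationship between the ring A C2 hydroxyl and the ring B C4' hydroxyl across the ketone and C1': joining the C2 oxygen to C1' turns each half into a spiro benzofuran-3-one cyclohexa-2',5'-dien-4'-one. In that form C1' is the acidic C2 methylene of a coumaranone, and C2'(OMe), C4'(=O) and C6'(CH3) map onto a five-carbon diynone.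

## Retrosynthesis

**19 to 18.** The two benzyl–oxygen bonds at ring A C6 are cut. The ring A oxygen that is not part of the furanone must be masked during the base-mediated key step, and benzyl is removed last under neutral conditions that spare the polyphenol. The forward step is a simple hydrogenolysis. Bis(benzyl ether) 18 differs from 19 only by these two groups.

**18 to 17.** The bond between the ring A C2 oxygen and C1' is re-formed in each half, giving bis(spirodienone) 17. The neighbouring cut, direct union of rings A and B at the carbonyl, would require a tetra-ortho-substituted ketone to be forged twice. In 17 ring B is a cross-conjugated dienone whose C1' is an sp3 carbon with two bonds that a carbanion can make. The forward step must deliver two electrons per dienone and expel the aryloxide; zinc in acetic acid is the known reagent for this.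

**17 to 7 and 14.** The C1'–C2' and C1'–C6' bonds are cut in both halves: four skeletal bonds and two rings. This leaves bis(coumaranone) 7, which carries only ring A chemistry, and two molecules of diynone 14. Diynone 14 holds every carbon and oxygen of ring B at the final oxidation level. An alkoxyethynyl vinyl ketone would give the ring one oxidation level too low and would cost a dehydrogenation. The forward step asks for carbon-selective attack by each coumaranone enolate and for complete reaction on both arms.

**14 to 10 and 12.** The acyl–alkynyl bond is cut. Weinreb amide 10 comes from but-2-ynoic acid (8). Lithium methoxyacetylide (12) is generated from chloroacetaldehyde dimethyl acetal (11). An amide is preferred to an aldehyde as the electrophile because the ketone oxidation level is reached directly.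

**7 to 6 to 5.** Both furanone O–CH2 bonds are cut (intramolecular ether formation forward), then the C–Br bonds. This returns to bis(acetophenone) 5. Its one free phenol per ring fixes which oxygen enters the furanone.

**5 to 4 to 1 and 2.** The benzyl ethers are removed, then the two aryl–CH2 bonds, giving two molecules of 2,6-dihydroxy-4-methoxyacetophenone (1) and one of formaldehyde (2). Bridging is placed first because 1 is symmetric and its two free ring positions are equivalent. Later bridging would have to compete with the coumaranone C2 methylene, or with the ring B positions ortho to the C4' hydroxyl.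

## Roads not taken

Alternative 1: six aryl C–O bonds by fluoride displacement.
- Cut: all six ring A C–O bonds of both halves.
- Forward key step: sodium benzyloxide in DMSO on hexafluoride A1 gives hexabenzyl ether A2.
- Merits: ring B arrives intact with its C2' methoxyl, no labile acceptor is needed, and there is no ambident enolate. In robustness of the reagents it is the better road.
- Weak points: each substitution makes the ring more electron-rich, so the third displacement per ring is slow. The twisted, hindered ketone activates poorly. The CH2 between two polyfluoroaryl rings is acidic under alkoxide in DMSO. All three ring A oxygens arrive identical, so the C4 methyl ether must be written in afterwards, selectively on both rings, before the MOM groups come off.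
- Comparison: the chosen plan carries the ring A methyl ether from the first compound and needs only two steps after the key step.

Alternative 2: pyrone unfolding and aldol closure.
- Cut: the C1'–C6' bond of each ring B.
- Forward key step: aqueous KOH opens bis(pyrone) A3 to bis(tetraketone) A4, which cyclises and dehydrates to A5.
- Merits: ring B is built from a cheap pyrone under simple conditions with no sensitive alkyne. This mirrors the polyketide folding and is attractive in material cost.
- Weak points: A4 can close in more than one aldol mode (the terminal methyl onto the C2' carbonyl competes) and can re-lactonise. A5 also has the wrong phenol free: the C2' hydroxyl that must be methylated is the chelated, hindered one, and the C4' hydroxyl is the reactive one. Protection, methylation and deprotection on both arms are therefore added before the four benzyl groups are removed.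
- Comparison: the chosen plan delivers the C2' methoxyl with the acceptor.

Alternative 3: aryne insertion into a bis(beta-keto ester).
- Cut: the C1'–C(=O) and C6'–CH2 bonds of both rings B.
- Forward key step: CsF releases aryne A8 from silyl triflate A7; A8 inserts into the C(O)–CH2 bond of bis(beta-keto ester) A6 to give A9.
- Merits: it is the most convergent way to the hindered diaryl ketone. The ring B oxygens are differentiated from the start, the methoxyl directs the insertion correctly, and no stereoisomer mixtures are carried. In these respects it equals or beats the chosen plan.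
- Weak points: the aryl anion must attack a ketone flanked by two benzyloxy groups, twice, and simple alpha-arylation competes. Each arm of A9 carries a CH2CO2Me where the target has CH3, so hydrolysis and decarboxylation of an arylacetic acid are needed on a polyphenol. A7 needs its own multi-step preparation.
- Comparison: in the chosen plan every carbon of the acceptor ends in ring B and nothing has to be excised.

Key step: step 7

Assumption: benzylation of 4 (step 2) is taken to occur at the bridge-remote hydroxyl of each ring, so 5–18 are drawn as the 7,7'-linked series. A ring benzylated at the bridge-flanked hydroxyl would give the 5-linked coumaranone regioisomer, which undergoes the same steps and becomes identical with 19 after step 9.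

Remark: steps 1 to 4 and 7 to 9 act on both halves of the dimer, so each consumes two molecules of the reagent or partner named. The half-converted species are not numbered, except in step 7 where they define the mechanism.

## Route

Step 1
Reactants: 1 1-(2,6-dihydroxy-4-methoxyphenyl)ethanone (two molecules); 2 formaldehyde
Product: 4 bis(3-acetyl-2,4-dihydroxy-6-methoxyphenyl)methane, via hydroxymethyl acetophenone 3 (not isolated)
Conditions: 1 (3.0 equiv), 37% aq. CH2O (1.0 equiv), H2SO4 (cat.), EtOH/H2O, 50 °C; excess 1 recovered
Reagents that add atoms: 1-(2,6-dihydroxy-4-methoxyphenyl)ethanone (the second molecule of 1), COc1cc(O)c(C(C)=O)c(O)c1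
Why: Acid-catalysed hydroxymethylation of one molecule of 1 at the doubly activated ring position (ortho to one hydroxyl, para to the other; both free positions of 1 are equivalent) gives 3, whose benzylic cation alkylates a second molecule of 1 with loss of water (Friedel–Crafts hydroxyalkylation–alkylation, the usual way to methylene-bridged acylphloroglucinols); the excess of 1 is meant to outcompete the remaining free position of 4.

Step 2
Reactants: 4 bis(3-acetyl-2,4-dihydroxy-6-methoxyphenyl)methane
Product: 5 bis[3-acetyl-4-(benzyloxy)-2-hydroxy-6-methoxyphenyl]methane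
Conditions: BnBr (2.1 equiv), K2CO3 (2.2 equiv), acetone, reflux
Reagents that add atoms: benzyl bromide, BrCc1ccccc1
Why: Williamson etherification; in a 2,6-dihydroxyaryl ketone only one hydroxyl is chelated by the carbonyl at a time, so the first benzylation per ring is fast and the remaining chelated hydroxyl reacts far more slowly, and the bridge-flanked hydroxyl is the more hindered one and should be the one left free.

Step 3
Reactants: 5 bis[3-acetyl-4-(benzyloxy)-2-hydroxy-6-methoxyphenyl]methane
Product: 6 bis[4-(benzyloxy)-3-(bromoacetyl)-2-hydroxy-6-methoxyphenyl]methane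
Conditions: CuBr2 (4.4 equiv), EtOAc/CHCl3 (1:1), reflux
Reagents that add atoms: copper dibromide, Br[Cu]Br
Why: Heterogeneous CuBr2 brominates the enol of an aryl methyl ketone selectively at the alpha carbon and stops at the monobromide; it is the usual reagent for 2-hydroxy-4,6-dialkoxyacetophenones, where molecular bromine would attack the ring.

Step 4
Reactants: 6 bis[4-(benzyloxy)-3-(bromoacetyl)-2-hydroxy-6-methoxyphenyl]methane
Product: 7 7,7'-methylenebis[4-(benzyloxy)-6-methoxybenzofuran-3(2H)-one]
Conditions: NaOAc (4 equiv), EtOH, reflux
Reagents that add atoms: none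
Why: Acetate deprotonates the chelated phenol and the phenoxide displaces the primary alpha-bromide in a 5-exo-tet intramolecular Williamson closure, the standard entry to benzofuran-3(2H)-ones; the weak base should not trigger aldol self-condensation of the product.

Step 5
Reactants: 8 but-2-ynoic acid
Product: 10 N-methoxy-N-methylbut-2-ynamide, via 1-(but-2-ynoyl)imidazole 9 (not isolated)
Conditions: CDI (1.1 equiv), CH2Cl2, 0 °C to rt; then MeNHOMe·HCl (1.2 equiv), rt
Reagents that add atoms: N,O-dimethylhydroxylamine hydrochloride, CNOC.Cl
Why: Carboxyl activation as the acyl imidazole followed by aminolysis (Weinreb amide formation); no acid chloride or free hydrogen halide is present, so nothing can add across the conjugated alkyne.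

Step 6
Reactants: 11 chloroacetaldehyde dimethyl acetal; 10 N-methoxy-N-methylbut-2-ynamide
Product: 14 1-methoxyhexa-1,4-diyn-3-one, via lithium methoxyacetylide 12 (not isolated), via lithium hemiaminal alkoxide 13 (not isolated)
Conditions: 11 (1.3 equiv), LiNEt2 (3.9 equiv), THF, −78 to 0 °C; then 10 (1.0 equiv), −78 °C; inverse quench into cold 1 M HCl/Et2O; used at once
Reagents that add atoms: none
Why: Three equivalents of LiNEt2 per acetal eliminate methanol and HCl from 11 and deprotonate the resulting methoxyacetylene to 12 (in situ alkoxyacetylide generation); 12 adds once to the Weinreb amide because the chelated adduct 13 does not collapse until the cold acidic quench, which also protonates both amines before they can add to the ynone.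

Step 7
Reactants: 7 7,7'-methylenebis[4-(benzyloxy)-6-methoxybenzofuran-3(2H)-one]; 14 1-methoxyhexa-1,4-diyn-3-one (two molecules)
Product: 17 7,7'-methylenebis[4-(benzyloxy)-2',6-dimethoxy-6'-methylspiro[benzofuran-2,1'-cyclohexa-2',5'-diene]-3,4'-dione] (spiro diastereomer mixture), via mono-adduct enynone 15 (not isolated), via mono-spiro dienone 16 (not isolated)
Conditions: 14 (2.5 equiv), KOtBu (0.4 equiv, added slowly in t-BuOH), THF/t-BuOH, 0 °C to rt
Reagents that add atoms: none
Why: Catalytic tert-butoxide converts a C2 methylene of 7 into a soft coumaranone enolate, which adds through carbon to the methyl-bearing alkyne carbon of 14 with anti protonation, giving enynone 15 with the acyl group cis to the new C–C bond; proton transfer then gives an extended enolate whose C2 attacks the methoxy-bearing alkyne carbon, and t-BuOH protonates the resulting vinyl anion to give the cross-conjugated dienone. The closest known reaction types are the double Michael spiroannulation of benzofuran-3(2H)-ones with alkoxyethynyl vinyl ketones and the [5+1] annulation of 1,4-diyn-3-ones with cyclic C–H acids. Each of the two cyclohexadienone rings is closed by a 6-endo-dig Michael addition, the only ring size the tether allows, so neither the enolate oxygen nor the gamma carbon can compete in the closure. The two spiro carbons form independently and with no controlling element, so 17 should be a mixture of the racemic and the meso diastereomer; this is harmless because step 8 destroys both centres. The selectivity needed is carbon over oxygen attack in the first, intermolecular addition, which the soft ynone acceptor and the potassium enolate in a protic medium favour. The order in which the two alkynes are attacked is irrelevant, since C1' ends bonded to both termini: the methoxy-bearing carbon becomes C2', the methyl-bearing carbon C6' and the ketone C4'. The second coumaranone unit reacts in the same way with a second molecule of 14 through 16; the excess of 14 and slow addition of base keep both arms supplied with acceptor.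

Step 8
Reactants: 17 7,7'-methylenebis[4-(benzyloxy)-2',6-dimethoxy-6'-methylspiro[benzofuran-2,1'-cyclohexa-2',5'-diene]-3,4'-dione]
Product: 18 bis[4-(benzyloxy)-2-hydroxy-3-(4-hydroxy-2-methoxy-6-methylbenzoyl)-6-methoxyphenyl]methane
Conditions: Zn dust (10 equiv), AcOH, rt
Reagents that add atoms: none
Why: Zinc transfers two electrons to each cross-conjugated dienone, the aryloxide on the spiro carbon is expelled and ring B aromatises to the C4' phenol (reductive cleavage of a 4-aryloxycyclohexa-2,5-dienone, the known opening of grisadienones to 2-hydroxybenzophenones); both spiro centres vanish and the diastereomers converge.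

Step 9
Reactants: 18 bis[4-(benzyloxy)-2-hydroxy-3-(4-hydroxy-2-methoxy-6-methylbenzoyl)-6-methoxyphenyl]methane
Product: 19 digriseophene A (bis[2,4-dihydroxy-3-(4-hydroxy-2-methoxy-6-methylbenzoyl)-6-methoxyphenyl]methane)
Conditions: H2 (1 atm), 10% Pd/C, EtOAc/MeOH, rt
Reagents that add atoms: none
Why: Hydrogenolysis of the two benzyl aryl ethers over Pd/C; the chelated, tetra-ortho-substituted diaryl ketone and the diarylmethane reduce far more slowly, and the neutral conditions spare the free polyphenol.

## Compound list

1 | 1-(2,6-dihydroxy-4-methoxyphenyl)ethanone | COc1cc(O)c(C(C)=O)c(O)c1 | starting material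
2 | formaldehyde | C=O | starting material
3 | 1-[2,6-dihydroxy-3-(hydroxymethyl)-4-methoxyphenyl]ethanone | COc1cc(O)c(C(C)=O)c(O)c1CO | intermediate (not isolated)
4 | bis(3-acetyl-2,4-dihydroxy-6-methoxyphenyl)methane | COc1cc(O)c(C(C)=O)c(O)c1Cc1c(OC)cc(O)c(C(C)=O)c1O | intermediate
5 | bis[3-acetyl-4-(benzyloxy)-2-hydroxy-6-methoxyphenyl]methane | COc1cc(OCc2ccccc2)c(C(C)=O)c(O)c1Cc1c(OC)cc(OCc2ccccc2)c(C(C)=O)c1O | intermediate
6 | bis[4-(benzyloxy)-3-(bromoacetyl)-2-hydroxy-6-methoxyphenyl]methane | COc1cc(OCc2ccccc2)c(C(=O)CBr)c(O)c1Cc1c(OC)cc(OCc2ccccc2)c(C(=O)CBr)c1O | intermediate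
7 | 7,7'-methylenebis[4-(benzyloxy)-6-methoxybenzofuran-3(2H)-one] | COc1cc(OCc2ccccc2)c2C(=O)COc2c1Cc1c(OC)cc(OCc2ccccc2)c2C(=O)COc12 | intermediate
8 | but-2-ynoic acid | CC#CC(=O)O | starting material
9 | 1-(but-2-ynoyl)-1H-imidazole | CC#CC(=O)n1ccnc1 | intermediate (not isolated)
10 | N-methoxy-N-methylbut-2-ynamide | CC#CC(=O)N(C)OC | intermediate
11 | chloroacetaldehyde dimethyl acetal (2-chloro-1,1-dimethoxyethane) | COC(CCl)OC | starting material
12 | lithium methoxyacetylide | [Li+].[C-]#COC | intermediate (not isolated)
13 | lithium 3-[methoxy(methyl)amino]-1-methoxyhexa-1,4-diyn-3-olate (racemic) | [Li+].CC#CC([O-])(C#COC)N(C)OC | intermediate (not isolated)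
14 | 1-methoxyhexa-1,4-diyn-3-one | COC#CC(=O)C#CC | intermediate
15 | mono-adduct: 7 carrying at C2 of one coumaranone a (Z)-6-methoxy-4-oxohex-2-en-5-yn-2-yl group (racemic at C2) | COc1cc(OCc2ccccc2)c2C(=O)C(/C(C)=C\C(=O)C#COC)Oc2c1Cc1c(OC)cc(OCc2ccccc2)c2C(=O)COc12 | intermediate (not isolated)
16 | mono-spiro dienone: one arm annulated to the 2'-methoxy-6'-methylspiro[benzofuran-2,1'-cyclohexa-2',5'-diene]-3,4'-dione, the other arm still a benzofuran-3(2H)-one (racemic) | COc1cc(OCc2ccccc2)c2C(=O)C3(Oc2c1Cc1c(OC)cc(OCc2ccccc2)c2C(=O)COc12)C(OC)=CC(=O)C=C3C | intermediate (not isolated)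
17 | 7,7'-methylenebis[4-(benzyloxy)-2',6-dimethoxy-6'-methylspiro[benzofuran-2,1'-cyclohexa-2',5'-diene]-3,4'-dione], racemic and meso diastereomers | COc1cc(OCc2ccccc2)c2C(=O)C3(Oc2c1Cc1c(OC)cc(OCc2ccccc2)c2C(=O)C4(Oc12)C(OC)=CC(=O)C=C4C)C(OC)=CC(=O)C=C3C | intermediate
18 | bis[4-(benzyloxy)-2-hydroxy-3-(4-hydroxy-2-methoxy-6-methylbenzoyl)-6-methoxyphenyl]methane | COc1cc(OCc2ccccc2)c(C(=O)c2c(C)cc(O)cc2OC)c(O)c1Cc1c(OC)cc(OCc2ccccc2)c(C(=O)c2c(C)cc(O)cc2OC)c1O | intermediate
19 | digriseophene A, bis[2,4-dihydroxy-3-(4-hydroxy-2-methoxy-6-methylbenzoyl)-6-methoxyphenyl]methane (achiral) | COc1cc(O)c(C(=O)c2c(C)cc(O)cc2OC)c(O)c1Cc1c(OC)cc(O)c(C(=O)c2c(C)cc(O)cc2OC)c1O | target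

## Step count and risks

Total: 9 steps. Longest linear sequence: 7 steps (1, 2, 3, 4, 7, 8, 9). The diynone branch (steps 5 and 6) joins at step 7.

**Step 7 (key step).** The most likely failure is loss of the diynone to alkoxide addition or base-induced oligomerisation before both arms are annulated, together with some oxygen attack by the ambident enolate. The result would be incomplete, one-armed annulation. The fallback uses the classical enone acceptor and adjusts the oxidation level afterwards. It sets out from 12 and 7. Acetylide 12 is added to (E)-but-2-enal to give (E)-1-methoxyhex-4-en-1-yn-3-ol F1, which MnO2 in CH2Cl2 oxidises to (E)-1-methoxyhex-4-en-1-yn-3-one F2. KOtBu-mediated double Michael addition of 7 to two molecules of F2 closes each ring 6-endo-trig and gives the bis(2'-methoxy-6'-methylcyclohex-2'-en-4'-one) spiro compound F3. Deprotonation at C5' with LiN(iPr)2 and trapping with TMSCl gives the bis(silyl dienol ether) F4. Saegusa–Ito oxidation of F4 with Pd(OAc)2 in MeCN introduces the C5'–C6' double bonds and returns to the route at 17.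

**Step 6.** The liberated diethylamine and N,O-dimethylhydroxylamine may add to the very electrophilic diynone during the quench, and the methoxyalkyne may be hydrated if the acid contact is long. The fallback separates C–C bond formation from the ketone oxidation level. From 12, addition to commercial but-2-ynal gives 1-methoxyhexa-1,4-diyn-3-ol F5, where no Michael acceptor is present when the amines are set free. Oxidation of F5 with MnO2 in CH2Cl2 under neutral conditions comes back at 14.

**Step 1.** Over-condensation is the risk: 4 keeps one activated position per ring and can be hydroxymethylated again, leading to trimers and oligomers. The fallback blocks that position. From 1, one equivalent of NBS gives 1-(3-bromo-2,6-dihydroxy-4-methoxyphenyl)ethanone F6. F6 has a single free ring position and can only dimerise with formaldehyde, giving bis(3-acetyl-5-bromo-2,4-dihydroxy-6-methoxyphenyl)methane F7. Hydrogenolysis of the two aryl bromides (H2, Pd/C, NaOAc, MeOH) returns to 4.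

**Step 2.** Statistical over- and under-benzylation, and benzylation at the bridge-flanked oxygen, may erode the yield of the one-per-ring ether. The fallback replaces selective protection by exhaustive protection and chelation-controlled deprotection. From 4, excess BnBr and K2CO3 in warm DMF give bis[3-acetyl-2,4-bis(benzyloxy)-6-methoxyphenyl]methane F8. MgBr2·OEt2 then removes one carbonyl-flanking benzyl group per ring (the magnesium phenoxide chelate protects the second) and returns to 5. The more crowded, bridge-flanked ether is expected to go first, and the other regioisomer is covered by the assumption stated before the steps.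

**Step 3.** Electrophilic bromination of the free, activated ring position, or loss of a benzyl group to the HBr evolved at reflux, could compete with alpha-bromination. The fallback brominates a preformed enol derivative at low temperature. From 5, TMSOTf and Et3N give the tetrakis(trimethylsilyl) bis(enol ether) F9. NBS in THF at −78 °C brominates the silyl enol ether carbons only, and mild aqueous work-up releases the phenols, returning to 6.

## Further compounds

F1 | step 7 | (E)-1-methoxyhex-4-en-1-yn-3-ol (racemic) | COC#CC(O)/C=C/C
F2 | step 7 | (E)-1-methoxyhex-4-en-1-yn-3-one | COC#CC(=O)/C=C/C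
F3 | step 7 | 7,7'-methylenebis[4-(benzyloxy)-2',6-dimethoxy-6'-methylspiro[benzofuran-2,1'-cyclohex-2'-ene]-3,4'-dione], mixture of diastereomers | COc1cc(OCc2ccccc2)c2C(=O)C3(Oc2c1Cc1c(OC)cc(OCc2ccccc2)c2C(=O)C4(Oc12)C(OC)=CC(=O)CC4C)C(OC)=CC(=O)CC3C
F4 | step 7 | 7,7'-methylenebis[4-(benzyloxy)-2',6-dimethoxy-6'-methyl-4'-(trimethylsilyloxy)spiro[benzofuran-2,1'-cyclohexa-2',4'-dien]-3-one], mixture of diastereomers | COc1cc(OCc2ccccc2)c2C(=O)C3(Oc2c1Cc1c(OC)cc(OCc2ccccc2)c2C(=O)C4(Oc12)C(OC)=CC(O[Si](C)(C)C)=CC4C)C(OC)=CC(O[Si](C)(C)C)=CC3C
F5 | step 6 | 1-methoxyhexa-1,4-diyn-3-ol (racemic) | COC#CC(O)C#CC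
F6 | step 1 | 1-(3-bromo-2,6-dihydroxy-4-methoxyphenyl)ethanone | COc1cc(O)c(C(C)=O)c(O)c1Br
F7 | step 1 | bis(3-acetyl-5-bromo-2,4-dihydroxy-6-methoxyphenyl)methane | COc1c(Br)c(O)c(C(C)=O)c(O)c1Cc1c(OC)c(Br)c(O)c(C(C)=O)c1O
F8 | step 2 | bis[3-acetyl-2,4-bis(benzyloxy)-6-methoxyphenyl]methane | COc1cc(OCc2ccccc2)c(C(C)=O)c(OCc2ccccc2)c1Cc1c(OC)cc(OCc2ccccc2)c(C(C)=O)c1OCc1ccccc1
F9 | step 3 | bis{4-(benzyloxy)-6-methoxy-2-(trimethylsilyloxy)-3-[1-(trimethylsilyloxy)ethenyl]phenyl}methane | COc1cc(OCc2ccccc2)c(C(=C)O[Si](C)(C)C)c(O[Si](C)(C)C)c1Cc1c(OC)cc(OCc2ccccc2)c(C(=C)O[Si](C)(C)C)c1O[Si](C)(C)C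
A1 | alternative 1 | bis{2,4,6-trifluoro-3-[2-methoxy-4-(methoxymethoxy)-6-methylbenzoyl]phenyl}methane | COCOc1cc(C)c(C(=O)c2c(F)cc(F)c(Cc3c(F)cc(F)c(C(=O)c4c(C)cc(OCOC)cc4OC)c3F)c2F)c(OC)c1
A2 | alternative 1 | bis{2,4,6-tris(benzyloxy)-3-[2-methoxy-4-(methoxymethoxy)-6-methylbenzoyl]phenyl}methane | COCOc1cc(C)c(C(=O)c2c(OCc3ccccc3)cc(OCc3ccccc3)c(Cc3c(OCc4ccccc4)cc(OCc4ccccc4)c(C(=O)c4c(C)cc(OCOC)cc4OC)c3OCc3ccccc3)c2OCc2ccccc2)c(OC)c1
A3 | alternative 2 | bis{2,4-bis(benzyloxy)-6-methoxy-3-[(6-methyl-4-oxo-4H-pyran-2-yl)acetyl]phenyl}methane | COc1cc(OCc2ccccc2)c(C(=O)Cc2cc(=O)cc(C)o2)c(OCc2ccccc2)c1Cc1c(OC)cc(OCc2ccccc2)c(C(=O)Cc2cc(=O)cc(C)o2)c1OCc1ccccc1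
A4 | alternative 2 | 1,1'-[methylenebis(2,4-bis(benzyloxy)-6-methoxy-3,1-phenylene)]bis(octane-1,3,5,7-tetraone) | COc1cc(OCc2ccccc2)c(C(=O)CC(=O)CC(=O)CC(C)=O)c(OCc2ccccc2)c1Cc1c(OC)cc(OCc2ccccc2)c(C(=O)CC(=O)CC(=O)CC(C)=O)c1OCc1ccccc1
A5 | alternative 2 | 2'-O-demethyl digriseophene A, ring A tetrabenzyl ether | COc1cc(OCc2ccccc2)c(C(=O)c2c(C)cc(O)cc2O)c(OCc2ccccc2)c1Cc1c(OC)cc(OCc2ccccc2)c(C(=O)c2c(C)cc(O)cc2O)c1OCc1ccccc1
A6 | alternative 3 | dimethyl 3,3'-[methylenebis(2,4-bis(benzyloxy)-6-methoxy-3,1-phenylene)]bis(3-oxopropanoate) | COc1cc(OCc2ccccc2)c(C(=O)CC(=O)OC)c(OCc2ccccc2)c1Cc1c(OC)cc(OCc2ccccc2)c(C(=O)CC(=O)OC)c1OCc1ccccc1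
A7 | alternative 3 | 5-(benzyloxy)-3-methoxy-2-(trimethylsilyl)phenyl trifluoromethanesulfonate | COc1cc(OCc2ccccc2)cc(OS(=O)(=O)C(F)(F)F)c1[Si](C)(C)C
A8 | alternative 3 | 5-(benzyloxy)-3-methoxybenzyne | COC1=CC(OCc2ccccc2)=CC#C1
A9 | alternative 3 | bis-benzophenone with CH2CO2Me at both C6' positions, hexabenzyl ether | COc1cc(OCc2ccccc2)c(C(=O)c2c(CC(=O)OC)cc(OCc3ccccc3)cc2OC)c(OCc2ccccc2)c1Cc1c(OC)cc(OCc2ccccc2)c(C(=O)c2c(CC(=O)OC)cc(OCc3ccccc3)cc2OC)c1OCc1ccccc1
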